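**Plan**

1. Retrosynthesis: both interflavan C4–C6 bonds are cut first (flavan-4-yl cation plus C6 of ring A of the next unit). All three units then reduce to one all-cis (2R,3R,4R)-flavan-3,4-diol, carried as its 3,4-cyclic carbonate 11. In 11 ring C is cut at O1–C2, then at C3–O (back to a C3–C4 epoxy alcohol), then at the C2–C3 aldol bond.
2. Forward: aldehyde 2 + ketone 3 → chalcone 4 → aryl Boc carbonate 5 → epoxy ketone 6 → threo epoxy alcohol 7 → ring C in one pot (Payne rearrangement, Boc shift, 6-endo oxirane opening) → 11. Then top unit (6-bromo diol 13) + 11 → dimer, carbonate off, + 11 → trimer, carbonate off, hydrogenolysis.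
3. Enabling feature: C2, C3 and C4 of ring C are three contiguous oxygen-bearing carbons, C2 is benzylic to the 4-oxygenated ring B, and O1 is a phenolic oxygen on C8a ortho to the C4 side chain. An oxirane can therefore be moved from C3–C4 to C2–C3 and then opened at C2 by O1.
4. Stereochemistry: C4 and C3 come from the catalyst-controlled enone epoxidation and C2 from the CBS reduction. The Payne step inverts C3 and the ring closure inverts C2, which gives the all-cis triad. Both interflavan C4 centres arise from attack anti to the axial 3-OH of the 2,3-cis cation (3,4-trans).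
5. Helpers: the aryl Boc group (phenol protection, acyl relay, ends as the cyclic carbonate that keeps C4 of the nucleophilic unit from ionising); bromine at C6 of the top unit (blocks self-condensation, lost in the last step); benzyl ethers.

Key step: step 6

Remark: flavan numbering (O1, C2, C3, C4, C4a, C5–C8, C8a; ring B = 2-aryl) is used throughout, also for open-chain precursors. The sense of induction of the La/BINOL epoxidation and of the CBS reduction is assigned from the chalcone and aryl alkyl ketone models, and the other catalyst enantiomer would be used if it proved opposite.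

**Step 1**
Reactants: 1 2,3,4-trihydroxybenzaldehyde
Product: 2 3,4-bis(benzyloxy)-2-hydroxybenzaldehyde
Conditions: BnBr (2.1 equiv), K2CO3 (2.1 equiv), DMF, 20 °C
Reagents that add atoms: benzyl bromide BrCc1ccccc1
Why: Williamson etherification in which the 2-OH, held in a hydrogen bond to the formyl group and therefore the least nucleophilic hydroxyl, should stay free while O-3 and O-4 are benzylated, as is known for 2,3,4-trihydroxyphenyl carbonyl compounds.

**Step 2**
Reactants: 2 3,4-bis(benzyloxy)-2-hydroxybenzaldehyde; 3 1-[4-(benzyloxy)phenyl]ethanone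
Product: 4 (E)-3-[3,4-bis(benzyloxy)-2-hydroxyphenyl]-1-[4-(benzyloxy)phenyl]prop-2-en-1-one
Conditions: KOH (3 equiv), EtOH/H2O, 20 °C; then AcOH to pH 5
Reagents that add atoms: none
Why: Claisen–Schmidt condensation in which the enolate of 3 adds to the non-enolisable aldehyde and E1cB dehydration gives the conjugated (E)-enone, the ortho-phenoxide being a spectator that is reprotonated with acetic acid (mineral acid is avoided because it would close the flavylium salt).

**Step 3**
Reactants: 4 (E)-3-[3,4-bis(benzyloxy)-2-hydroxyphenyl]-1-[4-(benzyloxy)phenyl]prop-2-en-1-one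
Product: 5 tert-butyl 2,3-bis(benzyloxy)-6-{(E)-3-[4-(benzyloxy)phenyl]-3-oxoprop-1-en-1-yl}phenyl carbonate
Conditions: Boc2O (1.2 equiv), DMAP (5 mol %), CH2Cl2, 0 → 20 °C
Reagents that add atoms: di-tert-butyl dicarbonate CC(C)(C)OC(=O)OC(=O)OC(C)(C)C
Why: DMAP-catalysed acylation of the phenol gives the aryl tert-butyl carbonate, which masks O1 during epoxidation and reduction and sits ortho to the side chain so that it can later be passed on to the C4 oxygen.

**Step 4**
Reactants: 5 tert-butyl 2,3-bis(benzyloxy)-6-{(E)-3-[4-(benzyloxy)phenyl]-3-oxoprop-1-en-1-yl}phenyl carbonate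
Product: 6 tert-butyl 2,3-bis(benzyloxy)-6-{(2R,3S)-3-[4-(benzyloxy)benzoyl]oxiran-2-yl}phenyl carbonate (trans-epoxy ketone; C4 R, C3 S)
Conditions: La(O-iPr)3 (5 mol %), (R)-BINOL (5 mol %), Ph3As=O (5 mol %), t-BuOOH (1.5 equiv), 4 Å MS, THF, 20 °C
Reagents that add atoms: tert-butyl hydroperoxide CC(C)(C)OO
Why: Catalytic asymmetric nucleophilic (Weitz–Scheffer-type) epoxidation of an (E)-chalcone, in which the La–BINOLate-bound tert-butylperoxide adds to one face of the enone and ring closure is faster than C–C rotation, so the trans-epoxide should form with the C4 (R) and C3 (S) centres set by the catalyst.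

**Step 5**
Reactants: 6 tert-butyl 2,3-bis(benzyloxy)-6-{(2R,3S)-3-[4-(benzyloxy)benzoyl]oxiran-2-yl}phenyl carbonate
Product: 7 tert-butyl 2,3-bis(benzyloxy)-6-[(2R,3R)-3-{(S)-[4-(benzyloxy)phenyl](hydroxy)methyl}oxiran-2-yl]phenyl carbonate (threo epoxy alcohol)
Conditions: (S)-2-methyl-CBS-oxazaborolidine (0.5 equiv), BH3·SMe2 (0.7 equiv), THF, −30 °C; MeOH quench
Reagents that add atoms: none
Why: Corey–Bakshi–Shibata reduction of an aryl ketone in which ring B is the large and the oxiranyl carbon the small substituent, so that the (S)-oxazaborolidine should deliver hydride to give the (S)-carbinol, which is the threo epoxy alcohol, under reagent control.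

**Step 6**
Reactants: 7 tert-butyl 2,3-bis(benzyloxy)-6-[(2R,3R)-3-{(S)-[4-(benzyloxy)phenyl](hydroxy)methyl}oxiran-2-yl]phenyl carbonate
Product: 11 3,4-cyclic carbonate of all-cis (2R,3R,4R)-7,8-bis(benzyloxy)-2-[4-(benzyloxy)phenyl]chromane-3,4-diol, via cis-epoxy aryl carbonate 8 (not isolated), via cis-epoxy phenol 9 (not isolated), via hydroxy tert-butyl carbonate 10 (not isolated)
Conditions: KN(SiMe3)2 (1.05 equiv), THF, −40 → 0 °C; AcOH (1.1 equiv) then PPTS (10 mol %), −20 → 20 °C; KOC(CH3)3 (0.3 equiv), 0 °C; one pot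
Reagents that add atoms: none
Why: Proposed new method: deprotonation of the C2 carbinol of 7 starts a Payne rearrangement in which the C2 alkoxide opens the C3–C4 oxirane at C3 (3-exo-tet, inversion at C3) and so turns the trans C3–C4 epoxide into the cis C2–C3 epoxide 8; the freed C4 alkoxide is trapped at once by 1,5 O-to-O transfer of the neighbouring aryl Boc group, which should make the otherwise unfavourable equilibrium irreversible, unmask the phenol O1 only once the cis-epoxide exists (9) and leave an electron-withdrawing carbonate on the benzylic C4 oxygen. Mild acid then lets O1 open the oxirane at the ring B benzylic carbon C2 with inversion in a 6-endo-tet closure of ring C (10), and catalytic alkoxide finally closes the cis-fused five-membered carbonate by attack of the 3-OH on the Boc carbonyl (5-exo-trig) with loss of tert-butoxide. The closest known reactions are the Payne rearrangement with in situ capture of the rearranged epoxy alkoxide and the acid-catalysed 6-endo cyclisation of ortho-hydroxyaryl-substituted aryl epoxides used for flavan-3-ols; the aryl carbonate relay that couples the two is the new element. C4 is never touched and keeps the configuration from step 4, C3 is fixed by the stereospecific Payne inversion (threo and trans give cis), and C2 by the SN2-type inversion at the cis-epoxide, which together should give the all-cis 2R,3R,4R array. The step needs 6-endo attack at C2 instead of 5-exo attack at C3, and inversion instead of an open benzylic cation: the first is secured by the 4-benzyloxyphenyl group on C2, by the deactivating carbonate next to C3 and by keeping the phenoxide cold until it is protonated, the second by the weak acid, the low temperature and the low polarity of the medium.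

**Step 7**
Reactants: 11 3,4-cyclic carbonate of all-cis (2R,3R,4R)-7,8-bis(benzyloxy)-2-[4-(benzyloxy)phenyl]chromane-3,4-diol
Product: 12 6-bromo derivative of 11
Conditions: NBS (1.0 equiv), MeCN/CH2Cl2, −20 → 0 °C, dark
Reagents that add atoms: N-bromosuccinimide O=C1CCC(=O)N1Br
Why: Electrophilic aromatic bromination at C6 of ring A, the free position para to O1 and ortho to the 7-benzyloxy group and thus the most electron-rich one, which is the site that must be blocked in the top unit.

**Step 8**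
Reactants: 12 6-bromo derivative of 11
Product: 13 (2R,3R,4R)-7,8-bis(benzyloxy)-2-[4-(benzyloxy)phenyl]-6-bromochromane-3,4-diol (all-cis)
Conditions: K2CO3 (0.2 equiv), MeOH/THF, 20 °C
Reagents that add atoms: none
Why: Base-catalysed transesterification of the five-membered carbonate with methanol frees the cis-3,4-diol without any ionisation at C4, so the configuration is retained and the 4-OH becomes available as a leaving group.

**Step 9**
Reactants: 13 (2R,3R,4R)-7,8-bis(benzyloxy)-2-[4-(benzyloxy)phenyl]-6-bromochromane-3,4-diol; 11 3,4-cyclic carbonate of all-cis (2R,3R,4R)-7,8-bis(benzyloxy)-2-[4-(benzyloxy)phenyl]chromane-3,4-diol (4 equiv, excess recovered)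
Product: 14 6-bromo-7,8,4'-tri-O-benzyl-epioritin-(4β→6)-[7,8,4'-tri-O-benzyl-epioritin-4α-ol 3,4-cyclic carbonate] (epioritin = (2R,3R)-2,3-cis-3,7,8,4'-tetrahydroxyflavan)
Conditions: Me3SiOTf (0.2 equiv), 4 Å MS, CH2Cl2, −78 → −30 °C; Et3N quench
Reagents that add atoms: none
Why: Friedel–Crafts-type alkylation through a flavan-4-yl cation in which the acid ionises the benzylic 4-OH of 13 with loss of water (cation stabilised by O1 and the 7-benzyloxy group) and C6 of ring A of 11 attacks anti to the axial 3-OH of the 2,3-cis cation to give the 3,4-trans (4β→6) bond, while 13 cannot self-condense (C6 brominated) and 11 should not ionise because its C4 oxygen is tied into the electron-poor cyclic carbonate.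

**Step 10**
Reactants: 14 6-bromo-7,8,4'-tri-O-benzyl-epioritin-(4β→6)-[7,8,4'-tri-O-benzyl-epioritin-4α-ol 3,4-cyclic carbonate]
Product: 15 6-bromo-7,8,4'-tri-O-benzyl-epioritin-(4β→6)-7,8,4'-tri-O-benzyl-epioritin-4α-ol
Conditions: K2CO3 (0.2 equiv), MeOH/THF, 20 °C
Reagents that add atoms: none
Why: Same carbonate methanolysis as in step 8, now unmasking the 3,4-diol of the middle unit and so turning the dimer into the next electrophile.

**Step 11**
Reactants: 15 6-bromo-7,8,4'-tri-O-benzyl-epioritin-(4β→6)-7,8,4'-tri-O-benzyl-epioritin-4α-ol; 11 3,4-cyclic carbonate of all-cis (2R,3R,4R)-7,8-bis(benzyloxy)-2-[4-(benzyloxy)phenyl]chromane-3,4-diol (4 equiv, excess recovered)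
Product: 16 6-bromo-tri-O-benzyl-epioritin-(4β→6)-tri-O-benzyl-epioritin-(4β→6)-[tri-O-benzyl-epioritin-4α-ol 3,4-cyclic carbonate]
Conditions: Me3SiOTf (0.2 equiv), 4 Å MS, CH2Cl2, −78 → −30 °C; Et3N quench
Reagents that add atoms: none
Why: Second flavan-4-yl cation arylation in which ionisation of the 4-OH of the middle unit of 15 with loss of water and attack of C6 of 11 anti to the axial 3-OH should give the second 3,4-trans (4β→6) bond, and 15 has no free C6 position so it cannot oligomerise.

**Step 12**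
Reactants: 16 6-bromo-tri-O-benzyl-epioritin-(4β→6)-tri-O-benzyl-epioritin-(4β→6)-[tri-O-benzyl-epioritin-4α-ol 3,4-cyclic carbonate]
Product: 17 6-bromo-nona-O-benzyl-epioritin-(4β→6)-epioritin-(4β→6)-epioritin-4α-ol
Conditions: K2CO3 (0.2 equiv), MeOH/THF, 20 °C
Reagents that add atoms: none
Why: Carbonate methanolysis under base liberates the cis-3,4-diol of the bottom unit without ionising C4, so the 4α-hydroxyl (all-cis) configuration made in step 6 is kept.

**Step 13**
Reactants: 17 6-bromo-nona-O-benzyl-epioritin-(4β→6)-epioritin-(4β→6)-epioritin-4α-ol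
Product: 18 epioritin-(4β→6)-epioritin-(4β→6)-epioritin-4α-ol (CNP0140823.1)
Conditions: H2 (1 atm), Pd(OH)2/C, Et3N (1.5 equiv), THF/MeOH/H2O, 20 °C
Reagents that add atoms: none
Why: Hydrogenolysis over Pd(OH)2/C removes the nine benzyl ethers and the aryl bromide in one operation, triethylamine taking up HBr and slowing cleavage of the benzylic C4–OH and O1–C2 bonds, to give the free nonaphenol.

**Compound list**

1 | 2,3,4-trihydroxybenzaldehyde | O=Cc1ccc(O)c(O)c1O | starting material
2 | 3,4-bis(benzyloxy)-2-hydroxybenzaldehyde | O=Cc1ccc(OCc2ccccc2)c(OCc2ccccc2)c1O | intermediate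
3 | 1-[4-(benzyloxy)phenyl]ethanone | CC(=O)c1ccc(OCc2ccccc2)cc1 | starting material
4 | (E)-3-[3,4-bis(benzyloxy)-2-hydroxyphenyl]-1-[4-(benzyloxy)phenyl]prop-2-en-1-one | O=C(/C=C/c1ccc(OCc2ccccc2)c(OCc2ccccc2)c1O)c1ccc(OCc2ccccc2)cc1 | intermediate
5 | tert-butyl 2,3-bis(benzyloxy)-6-{(E)-3-[4-(benzyloxy)phenyl]-3-oxoprop-1-en-1-yl}phenyl carbonate | CC(C)(C)OC(=O)Oc1c(/C=C/C(=O)c2ccc(OCc3ccccc3)cc2)ccc(OCc2ccccc2)c1OCc1ccccc1 | intermediate
6 | tert-butyl 2,3-bis(benzyloxy)-6-{(2R,3S)-3-[4-(benzyloxy)benzoyl]oxiran-2-yl}phenyl carbonate (trans-epoxide) | CC(C)(C)OC(=O)Oc1c(OCc2ccccc2)c(OCc2ccccc2)ccc1[C@H]1O[C@@H]1C(=O)c1ccc(OCc2ccccc2)cc1 | intermediate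
7 | tert-butyl 2,3-bis(benzyloxy)-6-[(2R,3R)-3-{(S)-[4-(benzyloxy)phenyl](hydroxy)methyl}oxiran-2-yl]phenyl carbonate (threo, trans-epoxide) | CC(C)(C)OC(=O)Oc1c(OCc2ccccc2)c(OCc2ccccc2)ccc1[C@H]1O[C@@H]1[C@@H](O)c1ccc(OCc2ccccc2)cc1 | intermediate
8 | tert-butyl 2,3-bis(benzyloxy)-6-{(R)-hydroxy[(2R,3S)-3-(4-(benzyloxy)phenyl)oxiran-2-yl]methyl}phenyl carbonate (cis-epoxide, present as its potassium alkoxide) | CC(C)(C)OC(=O)Oc1c(OCc2ccccc2)c(OCc2ccccc2)ccc1[C@@H](O)[C@H]1O[C@H]1c1ccc(OCc2ccccc2)cc1 | intermediate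
9 | tert-butyl (R)-[3,4-bis(benzyloxy)-2-hydroxyphenyl]{(2S,3S)-3-[4-(benzyloxy)phenyl]oxiran-2-yl}methyl carbonate (cis-epoxide) | Oc1c(OCc2ccccc2)c(OCc2ccccc2)ccc1[C@@H](OC(=O)OC(C)(C)C)[C@H]1O[C@H]1c1ccc(OCc2ccccc2)cc1 | intermediate
10 | all-cis 4-O-(tert-butoxycarbonyl) derivative of (2R,3R,4R)-7,8-bis(benzyloxy)-2-[4-(benzyloxy)phenyl]chromane-3,4-diol (3-OH free; descriptors of the parent diol) | c1cc2c(c(OCc3ccccc3)c1OCc1ccccc1)O[C@H](c1ccc(OCc3ccccc3)cc1)[C@H](O)[C@@H]2OC(=O)OC(C)(C)C | intermediate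
11 | 3,4-cyclic carbonate of all-cis (2R,3R,4R)-7,8-bis(benzyloxy)-2-[4-(benzyloxy)phenyl]chromane-3,4-diol (descriptors of the parent diol) | c1cc2c(c(OCc3ccccc3)c1OCc1ccccc1)O[C@H](c1ccc(OCc3ccccc3)cc1)[C@@H]1OC(=O)O[C@H]21 | intermediate
12 | 6-bromo derivative of 11 | Brc1cc2c(c(OCc3ccccc3)c1OCc1ccccc1)O[C@H](c1ccc(OCc3ccccc3)cc1)[C@@H]1OC(=O)O[C@H]21 | intermediate
13 | (2R,3R,4R)-7,8-bis(benzyloxy)-2-[4-(benzyloxy)phenyl]-6-bromochromane-3,4-diol (all-cis) | Brc1cc2c(c(OCc3ccccc3)c1OCc1ccccc1)O[C@H](c1ccc(OCc3ccccc3)cc1)[C@H](O)[C@@H]2O | intermediate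
14 | 6-bromo-7,8,4'-tri-O-benzyl-epioritin-(4β→6)-[7,8,4'-tri-O-benzyl-epioritin-4α-ol 3,4-cyclic carbonate] | c5ccccc5COc1ccc([C@H]2Oc3c(cc(Br)c(OCc5ccccc5)c3OCc5ccccc5)[C@H](c3cc4c(c(OCc5ccccc5)c3OCc5ccccc5)O[C@H](c3ccc(OCc5ccccc5)cc3)[C@@H]6OC(=O)O[C@H]46)[C@H]2O)cc1 | intermediate
15 | 6-bromo-7,8,4'-tri-O-benzyl-epioritin-(4β→6)-7,8,4'-tri-O-benzyl-epioritin-4α-ol | c5ccccc5COc1ccc([C@H]2Oc3c(cc(Br)c(OCc5ccccc5)c3OCc5ccccc5)[C@H](c3cc4c(c(OCc5ccccc5)c3OCc5ccccc5)O[C@H](c3ccc(OCc5ccccc5)cc3)[C@H](O)[C@@H]4O)[C@H]2O)cc1 | intermediate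
16 | 6-bromo-tri-O-benzyl-epioritin-(4β→6)-tri-O-benzyl-epioritin-(4β→6)-[tri-O-benzyl-epioritin-4α-ol 3,4-cyclic carbonate] | c5ccccc5COc1ccc([C@H]2Oc3c(cc(Br)c(OCc5ccccc5)c3OCc5ccccc5)[C@H](c3cc4c(c(OCc5ccccc5)c3OCc5ccccc5)O[C@H](c3ccc(OCc5ccccc5)cc3)[C@H](O)[C@H]4c3cc4c(c(OCc5ccccc5)c3OCc5ccccc5)O[C@H](c3ccc(OCc5ccccc5)cc3)[C@@H]6OC(=O)O[C@H]46)[C@H]2O)cc1 | intermediate
17 | 6-bromo-nona-O-benzyl-epioritin-(4β→6)-epioritin-(4β→6)-epioritin-4α-ol | c5ccccc5COc1ccc([C@H]2Oc3c(cc(Br)c(OCc5ccccc5)c3OCc5ccccc5)[C@H](c3cc4c(c(OCc5ccccc5)c3OCc5ccccc5)O[C@H](c3ccc(OCc5ccccc5)cc3)[C@H](O)[C@H]4c3cc4c(c(OCc5ccccc5)c3OCc5ccccc5)O[C@H](c3ccc(OCc5ccccc5)cc3)[C@H](O)[C@@H]4O)[C@H]2O)cc1 | intermediate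
18 | epioritin-(4β→6)-epioritin-(4β→6)-epioritin-4α-ol (CNP0140823.1) | Oc1ccc([C@H]2Oc3c(ccc(O)c3O)[C@H](c3cc4c(c(O)c3O)O[C@H](c3ccc(O)cc3)[C@H](O)[C@H]4c3cc4c(c(O)c3O)O[C@H](c3ccc(O)cc3)[C@H](O)[C@@H]4O)[C@H]2O)cc1 | target

**Totals and risks**

Total step count: 13. Longest linear sequence: 13 steps (1 → 18; compound 11 re-enters the line in steps 9 and 11).

Steps most likely to fail:

1. Step 6 (Proposed new method). What may go wrong: 5-exo attack of the phenoxide at C3 before it is protonated; opening of the cis-epoxide through an open benzylic cation, which would scramble C2; incomplete Payne transfer. Fallback, known chemistry only, setting out from 5 and coming back at 11: the epoxidation of step 4 is run with (S)-BINOL to give the enantiomeric trans-epoxy ketone F1. Zn(BH4)2 in Et2O at −20 °C (aqueous NH4Cl quench) reduces it under chelation control to the erythro epoxy alcohol F2. Ti(O-iPr)4 and PhCO2H open the oxirane at the benzylic carbon C4, distal to the hydroxyl, with inversion to give the C4 benzoate of the open-chain triol F3. Piperidine removes the aryl Boc group to give the phenol F4. HC(OEt)3 with PPTS turns the C2/C3 diol into the cyclic orthoformate F5, which O1 opens at C2 with inversion (the standard flavan-3-ol ring closure) to give the all-cis 3-O-formyl-4-O-benzoyl flavan F6. K2CO3 in MeOH gives the all-cis diol F7, and 1,1'-carbonyldiimidazole closes the carbonate to return to 11. In this variant C3 is retained and C4 is inverted, which is why the other epoxide enantiomer is needed.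

2. Step 5. What may go wrong: reagent control failing to override the erythro preference of the epoxy ketone; borane-induced reductive opening of the electron-rich oxirane. Fallback, setting out from 5 and coming back at 7: the carbinol centre is set before the oxirane. Base-free Noyori hydrogenation of the enone carbonyl (RuH(BH4)[xylbinap][dpen], H2, i-PrOH, catalyst enantiomer chosen for the (R)-alcohol) gives the (R,E)-allylic alcohol F8. Shi epoxidation (D-fructose-derived ketone, KHSO5, pH 10.5 buffer, MeCN/dimethoxymethane, 0 °C) then sets the (2R,3R)-oxirane under reagent control and gives 7.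

3. Step 9 (the same issues apply to step 11). What may go wrong: O-alkylation by the free hydroxyls competing with C-alkylation; attack at C5 instead of C6; partial ionisation of the carbonate-protected partner under the Lewis acid, leading to oligomers. Fallback, setting out from 13 and coming back at 14: BnSH with AcOH converts 13 into the 4β-benzylsulfanyl flavan-3-ol F9 (3,4-trans). AgBF4 in THF at 0 °C, acting as a thiophile, then releases the C4 cation under neutral conditions in the presence of excess 11 to give 14, a mode of activation that leaves a 4-oxygenated nucleophilic partner untouched.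

**Further compounds**

F1 | step 6 | tert-butyl 2,3-bis(benzyloxy)-6-{(2S,3R)-3-[4-(benzyloxy)benzoyl]oxiran-2-yl}phenyl carbonate (enantiomer of 6) | CC(C)(C)OC(=O)Oc1c(OCc2ccccc2)c(OCc2ccccc2)ccc1[C@@H]1O[C@H]1C(=O)c1ccc(OCc2ccccc2)cc1
F2 | step 6 | tert-butyl 2,3-bis(benzyloxy)-6-[(2S,3S)-3-{(S)-[4-(benzyloxy)phenyl](hydroxy)methyl}oxiran-2-yl]phenyl carbonate (erythro epoxy alcohol) | CC(C)(C)OC(=O)Oc1c(OCc2ccccc2)c(OCc2ccccc2)ccc1[C@@H]1O[C@H]1[C@@H](O)c1ccc(OCc2ccccc2)cc1
F3 | step 6 | (1R,2S,3S)-1-[3,4-bis(benzyloxy)-2-(tert-butoxycarbonyloxy)phenyl]-3-[4-(benzyloxy)phenyl]-2,3-dihydroxypropyl benzoate (C4 benzoate; C4 inverted relative to F2) | CC(C)(C)OC(=O)Oc1c(OCc2ccccc2)c(OCc2ccccc2)ccc1[C@@H](OC(=O)c1ccccc1)[C@@H](O)[C@@H](O)c1ccc(OCc2ccccc2)cc1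
F4 | step 6 | (1R,2S,3S)-1-[3,4-bis(benzyloxy)-2-hydroxyphenyl]-3-[4-(benzyloxy)phenyl]-2,3-dihydroxypropyl benzoate (same configuration as F3) | Oc1c(OCc2ccccc2)c(OCc2ccccc2)ccc1[C@@H](OC(=O)c1ccccc1)[C@@H](O)[C@@H](O)c1ccc(OCc2ccccc2)cc1
F5 | step 6 | C2/C3 cyclic ethyl orthoformate of F4 (2-ethoxy-1,3-dioxolane; C2, C3 and C4 as in F4, orthoester carbon unassigned) | Oc1c(OCc2ccccc2)c(OCc2ccccc2)ccc1[C@@H](OC(=O)c1ccccc1)[C@H]1OC(OCC)O[C@H]1c1ccc(OCc2ccccc2)cc1
F6 | step 6 | all-cis 3-O-formyl-4-O-benzoyl derivative of (2R,3R,4R)-7,8-bis(benzyloxy)-2-[4-(benzyloxy)phenyl]chromane-3,4-diol | c1cc2c(c(OCc3ccccc3)c1OCc1ccccc1)O[C@H](c1ccc(OCc3ccccc3)cc1)[C@H](OC=O)[C@@H]2OC(=O)c1ccccc1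
F7 | step 6 | (2R,3R,4R)-7,8-bis(benzyloxy)-2-[4-(benzyloxy)phenyl]chromane-3,4-diol (all-cis) | c1cc2c(c(OCc3ccccc3)c1OCc1ccccc1)O[C@H](c1ccc(OCc3ccccc3)cc1)[C@H](O)[C@@H]2O
F8 | step 5 | tert-butyl 2,3-bis(benzyloxy)-6-{(R,E)-3-[4-(benzyloxy)phenyl]-3-hydroxyprop-1-en-1-yl}phenyl carbonate | CC(C)(C)OC(=O)Oc1c(OCc2ccccc2)c(OCc2ccccc2)ccc1/C=C/[C@@H](O)c1ccc(OCc2ccccc2)cc1
F9 | step 9 | (2R,3S,4S)-7,8-bis(benzyloxy)-2-[4-(benzyloxy)phenyl]-4-(benzylsulfanyl)-6-bromochroman-3-ol (2,3-cis-3,4-trans, sulfur 4β; C2 and C3 spatially as in 13) | Brc1cc2c(c(OCc3ccccc3)c1OCc1ccccc1)O[C@H](c1ccc(OCc3ccccc3)cc1)[C@H](O)[C@H]2SCc1ccccc1
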